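The lactone is numbered as a germacranolide. The five-membered lactone ring (O, C12, C11, C7, C6) is read as CO2 laid across an allene C6=C7=C11. An open-chain, axially chiral allenylstannane that carries the whole C5–C8 chain is lithiated at C11, carboxylated with CO2 and iodolactonised in the same flask. This one operation makes C11–C12, O–C6 and C7–I, and it sets C6 by axial-to-central chirality transfer. It exploits that O–C12(=O) is CO2 and that the ring-fusion carbon C7 is the central allene carbon, which takes up iodine. That iodide then closes the ten-membered ring on the C8 aldehyde. The chain grows from but-3-yn-1-ol by two methylalumination cycles.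

Key step: step 10

Numbering: C8 carries the methacrylate and C9 is the CH2 next to it. C10=C1 and C4=C5 are the two E-alkenes. C2 carries the secondary acetate and C3 is a CH2. C6 carries the lactone oxygen, C7=C11 is the butenolide alkene, C12 is the lactone carbonyl and C13 is the acetoxymethyl carbon. The target is 2R,6R,8S. TBS = tert-butyldimethylsilyl, PMB = 4-methoxybenzyl.

Assumption: the facial sense quoted for (R)-TRIP and (R,R)-ProPhenol follows the usual models for these catalysts; if either proved opposite, its antipode would be used.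

Step 1
Reactants: 1 but-3-yn-1-ol
Product: 2 1-[(but-3-yn-1-yloxy)methyl]-4-methoxybenzene
Conditions: NaH, PMBCl, Bu4NI (cat.), THF, 0 °C to rt
Reagents that add atoms: 4-methoxybenzyl chloride COc1ccc(CCl)cc1
Why: Williamson etherification masks the future C8 oxygen as an ether that survives organoaluminium, organolithium and organocopper reagents and can later be removed oxidatively.

Step 2
Reactants: 2 1-[(but-3-yn-1-yloxy)methyl]-4-methoxybenzene
Product: 5 (E)-5-(4-methoxybenzyloxy)-3-methylpent-2-en-1-ol, via alkenylalane 3 (not isolated), via lithium aluminate 4 (not isolated)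
Conditions: AlMe3, Cp2ZrCl2 (cat.), CH2Cl2, 0 °C to rt; n-BuLi, THF, −78 °C; (CH2O)n, −78 °C to rt
Reagents that add atoms: trimethylaluminium C[Al](C)C; n-butyllithium [Li]CCCC (kept only in 4); formaldehyde from paraformaldehyde C=O
Why: Negishi carboalumination adds methyl and aluminium syn and places aluminium on the terminal carbon, so C10=C1 is formed as the E-alkene, and the ate complex is hydroxymethylated with retention.

Step 3
Reactants: 5 (E)-5-(4-methoxybenzyloxy)-3-methylpent-2-en-1-ol
Product: 6 (E)-5-(4-methoxybenzyloxy)-3-methylpent-2-enal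
Conditions: MnO2, CH2Cl2, rt
Reagents that add atoms: none
Why: Heterogeneous MnO2 oxidation is selective for allylic alcohols and neutral, so the enal should form without E/Z isomerisation.

Step 4
Reactants: 6 (E)-5-(4-methoxybenzyloxy)-3-methylpent-2-enal; 7 allenylboronic acid pinacol ester
Product: 8 (4R,5E)-8-(4-methoxybenzyloxy)-6-methyloct-5-en-1-yn-4-ol
Conditions: (R)-TRIP (cat.), 4 Å MS, toluene, −20 °C
Reagents that add atoms: none
Why: Chiral-phosphoric-acid-catalysed propargylboration runs by SE2' attack of the allenylboronate through a closed six-membered transition state in which the (R)-catalyst blocks one aldehyde face, which sets C2 as R.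

Step 5
Reactants: 8 (4R,5E)-8-(4-methoxybenzyloxy)-6-methyloct-5-en-1-yn-4-ol
Product: 9 TBS ether of 8
Conditions: TBSCl, imidazole, DMF, rt
Reagents that add atoms: tert-butyldimethylsilyl chloride CC(C)(C)[Si](C)(C)Cl
Why: Silylation at oxygen leaves C2 untouched and gives an ether that tolerates AlMe3, n-BuLi and the stannylcopper reagent used later.

Step 6
Reactants: 9 TBS ether of 8
Product: 12 (2E,5R,6E)-5-(TBS-oxy)-9-(4-methoxybenzyloxy)-3,7-dimethylnona-2,6-dien-1-ol, via dienylalane 10 (not isolated), via lithium aluminate 11 (not isolated)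
Conditions: AlMe3, Cp2ZrCl2 (cat.), CH2Cl2, 0 °C to rt; n-BuLi, THF, −78 °C; (CH2O)n, −78 °C to rt
Reagents that add atoms: trimethylaluminium C[Al](C)C; n-butyllithium [Li]CCCC (kept only in 11); formaldehyde from paraformaldehyde C=O
Why: A second Negishi carboalumination and hydroxymethylation builds C4(Me)=C5 as the E-alkene by syn addition and adds C6, while the silyl and PMB ethers are inert.

Step 7
Reactants: 12 (2E,5R,6E)-5-(TBS-oxy)-9-(4-methoxybenzyloxy)-3,7-dimethylnona-2,6-dien-1-ol
Product: 13 (2E,5R,6E)-5-(TBS-oxy)-9-(4-methoxybenzyloxy)-3,7-dimethylnona-2,6-dienal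
Conditions: MnO2, CH2Cl2, rt
Reagents that add atoms: none
Why: Neutral MnO2 oxidation of the primary allylic alcohol gives the C6 enal without touching the protected allylic C2 oxygen or the alkene geometry.

Step 8
Reactants: 13 (2E,5R,6E)-5-(TBS-oxy)-9-(4-methoxybenzyloxy)-3,7-dimethylnona-2,6-dienal; 14 tert-butyldimethyl(prop-2-yn-1-yloxy)silane
Product: 16 (4S,5E,8R,9E)-1,8-bis(TBS-oxy)-12-(4-methoxybenzyloxy)-6,10-dimethyldodeca-5,9-dien-2-yn-4-ol, via alkynylzinc 15 (not isolated)
Conditions: Me2Zn, (R,R)-ProPhenol (cat.), Ph3P=O (cat.), toluene, 0 °C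
Reagents that add atoms: dimethylzinc C[Zn]C (kept only in 15)
Why: In the zinc–ProPhenol asymmetric alkynylation of an enal the dinuclear zinc complex binds aldehyde and alkynylzinc 15 and delivers the alkyne to one face, which sets C6 as S under catalyst control because C2 is remote.

Step 9
Reactants: 16 (4S,5E,8R,9E)-1,8-bis(TBS-oxy)-12-(4-methoxybenzyloxy)-6,10-dimethyldodeca-5,9-dien-2-yn-4-ol
Product: 18 (Ra,5E,8R,9E)-1,8-bis(TBS-oxy)-12-(4-methoxybenzyloxy)-6,10-dimethyl-2-(tributylstannyl)dodeca-2,3,5,9-tetraene, via mesylate 17 (not isolated)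
Conditions: n-BuLi, THF, −78 °C, then MsCl; cannulated into Bu3SnCu (from Bu3SnH, LiN(iPr)2, then CuBr·SMe2), THF, −78 °C
Reagents that add atoms: methanesulfonyl chloride CS(=O)(=O)Cl (kept only in 17); tributyltin hydride CCCC[SnH](CCCC)CCCC
Why: The sulfonate is made and consumed at −78 °C and is displaced by the stannylcopper reagent in an anti SN2' substitution at the alkyne terminus C11 (the alkene terminus C4 is fully substituted and less accessible), so the 6S centre is translated into the Ra axis.

Step 10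
Reactants: 18 (Ra,5E,8R,9E)-1,8-bis(TBS-oxy)-12-(4-methoxybenzyloxy)-6,10-dimethyl-2-(tributylstannyl)dodeca-2,3,5,9-tetraene
Product: 21 (5R)-3-(TBS-oxymethyl)-4-iodo-5-[(1E,4R,5E)-4-(TBS-oxy)-8-(4-methoxybenzyloxy)-2,6-dimethylocta-1,5-dienyl]furan-2(5H)-one, via allenyllithium 19 (not isolated), via lithium allenoate 20 (not isolated)
Conditions: n-BuLi, THF, −78 °C; CO2 (dry gas), −78 °C; I2 in THF, −78 to 0 °C
Reagents that add atoms: n-butyllithium [Li]CCCC (lithium kept only in 19 and 20); carbon dioxide O=C=O; iodine II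
Why: Tin–lithium exchange gives the 1-lithioallene 19, whose C11–Li bond attacks CO2 at the metal-bearing carbon (carboxylation of a lithioallene, a known route to 2,3-allenoic acids) and forms C11–C12 with retention of the axis; iodine then activates the C6=C7 bond of carboxylate 20, the carboxylate oxygen closes on C6 and iodine ends on the central carbon C7 (iodolactonisation of a 2,3-allenoate, a known route to β-iodobutenolides). The only ring closed is the five-membered lactone, by 5-endo-trig attack of oxygen on C6 anti to the iodonium. C6 is the only new stereocentre and is fixed by axial-to-central chirality transfer: the carboxylate sits on one face of the C6=C7 π bond, so the Ra axis gives 6R, which is overall inversion relative to the 6S carbinol 16. Three selectivities are needed: uptake of CO2 at C11 and not at C6 or C4 of the conjugated anion (hard electrophile, contact ion pair at −78 °C), no racemisation or loss of silanolate from C13 before trapping (short lifetime at −78 °C), and productive attack of iodine on the allene only (iodonium formation at the two trisubstituted alkenes is reversible and finds no internal nucleophile).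

Step 11
Reactants: 21 (5R)-β-iodobutenolide PMB ether
Product: 22 (5R)-3-(TBS-oxymethyl)-5-[(1E,4R,5E)-4-(TBS-oxy)-8-hydroxy-2,6-dimethylocta-1,5-dienyl]-4-iodofuran-2(5H)-one
Conditions: DDQ, CH2Cl2/pH 7 buffer, 0 °C
Reagents that add atoms: none
Why: Oxidative PMB cleavage (hydride abstraction from the electron-rich benzylic position, then hydrolysis) leaves silyl ethers, vinyl iodide and butenolide untouched.

Step 12
Reactants: 22 primary alcohol
Product: 23 (3E,5R,7E)-5-(TBS-oxy)-8-[(2R)-4-(TBS-oxymethyl)-3-iodo-5-oxo-2,5-dihydrofuran-2-yl]-3,7-dimethylocta-3,7-dienal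
Conditions: Dess–Martin periodinane, NaHCO3, CH2Cl2, 0 °C
Reagents that add atoms: none
Why: Dess–Martin oxidation under bicarbonate buffer is fast and neutral, so the β,γ-unsaturated C8 aldehyde should not slip into conjugation and C6 should not epimerise.

Step 13
Reactants: 23 iodo aldehyde
Product: 25 (2R,6R,8S)-2,13-bis(TBS-oxy)-8-hydroxygermacra-1(10)E,4E,7(11)-trien-12,6-olide, via alkenylchromium 24 (not isolated)
Conditions: CrCl2 (excess), NiCl2 (cat.), DMSO, rt, slow addition at high dilution
Reagents that add atoms: chromium dichloride Cl[Cr]Cl (kept only in 24)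
Why: In the Nozaki–Hiyama–Kishi macrocyclisation zerovalent nickel inserts into C7–I, the alkenyl group passes to trivalent chromium and adds chemoselectively to the aldehyde, and C8 is set by macrocyclic substrate control because the resident C6 centre on the rigid butenolide decides which aldehyde face can reach C7 in the crown-like closing conformer, the 6,8-cis (8S) alcohol being expected.

Step 14
Reactants: 25 macrocyclic 8S alcohol
Product: 26 8-O-methacryloyl derivative of 25
Conditions: methacrylic anhydride, DMAP (cat.), Et3N, CH2Cl2, 0 °C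
Reagents that add atoms: methacrylic anhydride C=C(C)C(=O)OC(=O)C(C)=C
Why: DMAP-catalysed acylation takes place at oxygen with retention at C8 and is mild enough for the acidic C6–H.

Step 15
Reactants: 26 8-O-methacryloyl bis-TBS ether
Product: 27 (2R,6R,8S)-2,13-dihydroxy-8-methacryloyloxygermacra-1(10)E,4E,7(11)-trien-12,6-olide
Conditions: HF·pyridine, pyridine, THF, 0 °C to rt
Reagents that add atoms: none
Why: Fluoride-driven desilylation in a buffered, non-basic medium removes both TBS groups while methacrylate, butenolide and the three stereocentres stay intact.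

Step 16
Reactants: 27 2,13-diol
Product: 28 CNP0309304.1
Conditions: Ac2O, pyridine, DMAP (cat.), CH2Cl2, 0 °C
Reagents that add atoms: acetic anhydride CC(=O)OC(C)=O
Why: Acetylation of the secondary C2 and primary C13 hydroxy groups at oxygen gives the target without change at any stereocentre.

Compound list
1 | but-3-yn-1-ol | C#CCCO | starting material
2 | 1-[(but-3-yn-1-yloxy)methyl]-4-methoxybenzene | COc1ccc(COCCC#C)cc1 | intermediate
3 | dimethyl[(E)-4-(4-methoxybenzyloxy)-2-methylbut-1-enyl]alane | COc1ccc(COCC/C(C)=C/[Al](C)C)cc1 | intermediate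
4 | lithium butyl(dimethyl)[(E)-4-(4-methoxybenzyloxy)-2-methylbut-1-enyl]aluminate | COc1ccc(COCC/C(C)=C/[Al-](C)(C)CCCC)cc1.[Li+] | intermediate
5 | (E)-5-(4-methoxybenzyloxy)-3-methylpent-2-en-1-ol | COc1ccc(COCC/C(C)=C/CO)cc1 | intermediate
6 | (E)-5-(4-methoxybenzyloxy)-3-methylpent-2-enal | COc1ccc(COCC/C(C)=C/C=O)cc1 | intermediate
7 | allenylboronic acid pinacol ester | C=C=CB1OC(C)(C)C(C)(C)O1 | starting material
8 | (4R,5E)-8-(4-methoxybenzyloxy)-6-methyloct-5-en-1-yn-4-ol | COc1ccc(COCC/C(C)=C/[C@H](O)CC#C)cc1 | intermediate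
9 | TBS ether of 8 | COc1ccc(COCC/C(C)=C/[C@H](O[Si](C)(C)C(C)(C)C)CC#C)cc1 | intermediate
10 | (1E,4R,5E)-dienyl(dimethyl)alane from 9 (Al on C5, new methyl on C4) | COc1ccc(COCC/C(C)=C/[C@H](O[Si](C)(C)C(C)(C)C)C/C(C)=C/[Al](C)C)cc1 | intermediate
11 | lithium butyl(dimethyl)aluminate of 10 | COc1ccc(COCC/C(C)=C/[C@H](O[Si](C)(C)C(C)(C)C)C/C(C)=C/[Al-](C)(C)CCCC)cc1.[Li+] | intermediate
12 | (2E,5R,6E)-5-(TBS-oxy)-9-(4-methoxybenzyloxy)-3,7-dimethylnona-2,6-dien-1-ol | COc1ccc(COCC/C(C)=C/[C@H](O[Si](C)(C)C(C)(C)C)C/C(C)=C/CO)cc1 | intermediate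
13 | (2E,5R,6E)-5-(TBS-oxy)-9-(4-methoxybenzyloxy)-3,7-dimethylnona-2,6-dienal | COc1ccc(COCC/C(C)=C/[C@H](O[Si](C)(C)C(C)(C)C)C/C(C)=C/C=O)cc1 | intermediate
14 | tert-butyldimethyl(prop-2-yn-1-yloxy)silane | C#CCO[Si](C)(C)C(C)(C)C | starting material
15 | methyl[3-(TBS-oxy)prop-1-ynyl]zinc | C[Zn]C#CCO[Si](C)(C)C(C)(C)C | intermediate
16 | (4S,5E,8R,9E)-1,8-bis(TBS-oxy)-12-(4-methoxybenzyloxy)-6,10-dimethyldodeca-5,9-dien-2-yn-4-ol (6S,2R in germacrane numbering) | COc1ccc(COCC/C(C)=C/[C@H](O[Si](C)(C)C(C)(C)C)C/C(C)=C/[C@H](O)C#CCO[Si](C)(C)C(C)(C)C)cc1 | intermediate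
17 | methanesulfonate of 16 | COc1ccc(COCC/C(C)=C/[C@H](O[Si](C)(C)C(C)(C)C)C/C(C)=C/[C@H](OS(C)(=O)=O)C#CCO[Si](C)(C)C(C)(C)C)cc1 | intermediate
18 | (Ra)-allenylstannane, tin on C11 anti to the departed C6 oxygen | COc1ccc(COCC/C(C)=C/[C@H](O[Si](C)(C)C(C)(C)C)C/C(C)=C/C=[C@]=C(CO[Si](C)(C)C(C)(C)C)[Sn](CCCC)(CCCC)CCCC)cc1 | intermediate
19 | allenyllithium, Li in place of tin, same axial sense | COc1ccc(COCC/C(C)=C/[C@H](O[Si](C)(C)C(C)(C)C)C/C(C)=C/C=[C@]=C(CO[Si](C)(C)C(C)(C)C)[Li])cc1 | intermediate
20 | lithium (Ra)-allenoate, carboxylate on C11 | COc1ccc(COCC/C(C)=C/[C@H](O[Si](C)(C)C(C)(C)C)C/C(C)=C/C=[C@]=C(CO[Si](C)(C)C(C)(C)C)C(=O)[O-])cc1.[Li+] | intermediate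
21 | (5R)-3-(TBS-oxymethyl)-4-iodo-5-[(1E,4R,5E)-4-(TBS-oxy)-8-(4-methoxybenzyloxy)-2,6-dimethylocta-1,5-dienyl]furan-2(5H)-one | COc1ccc(COCC/C(C)=C/[C@H](O[Si](C)(C)C(C)(C)C)C/C(C)=C/[C@H]2OC(=O)C(CO[Si](C)(C)C(C)(C)C)=C2I)cc1 | intermediate
22 | primary C8 alcohol from 21 | OCC/C(C)=C/[C@H](O[Si](C)(C)C(C)(C)C)C/C(C)=C/[C@H]1OC(=O)C(CO[Si](C)(C)C(C)(C)C)=C1I | intermediate
23 | C8 aldehyde from 22 | O=CC/C(C)=C/[C@H](O[Si](C)(C)C(C)(C)C)C/C(C)=C/[C@H]1OC(=O)C(CO[Si](C)(C)C(C)(C)C)=C1I | intermediate
24 | C7 alkenylchromium dichloride from 23 | O=CC/C(C)=C/[C@H](O[Si](C)(C)C(C)(C)C)C/C(C)=C/[C@H]1OC(=O)C(CO[Si](C)(C)C(C)(C)C)=C1[Cr](Cl)Cl | intermediate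
25 | (2R,6R,8S)-2,13-bis(TBS-oxy)-8-hydroxygermacra-1(10)E,4E,7(11)-trien-12,6-olide | O[C@H]1C/C(C)=C/[C@H](O[Si](C)(C)C(C)(C)C)C/C(C)=C/[C@H]2OC(=O)C(CO[Si](C)(C)C(C)(C)C)=C12 | intermediate
26 | 8-O-methacryloyl derivative of 25 | C=C(C)C(=O)O[C@H]1C/C(C)=C/[C@H](O[Si](C)(C)C(C)(C)C)C/C(C)=C/[C@H]2OC(=O)C(CO[Si](C)(C)C(C)(C)C)=C12 | intermediate
27 | (2R,6R,8S)-2,13-dihydroxy-8-methacryloyloxygermacra-1(10)E,4E,7(11)-trien-12,6-olide | C=C(C)C(=O)O[C@H]1C/C(C)=C/[C@H](O)C/C(C)=C/[C@H]2OC(=O)C(CO)=C12 | intermediate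
28 | CNP0309304.1, (2R,6R,8S)-2,13-diacetoxy-8-methacryloyloxygermacra-1(10)E,4E,7(11)-trien-12,6-olide | C=C(C)C(=O)O[C@H]1C/C(C)=C/[C@H](OC(C)=O)C/C(C)=C/[C@H]2OC(=O)C(COC(C)=O)=C12 | target

Total step count: 16. Longest linear sequence: 16 steps, from 1 to 28 (7 and 14 are purchased).

Steps most likely to fail

Risk 1, step 10. The carbanion of 19 is conjugated through C6=C7 with the C4=C5 alkene, so charge can spread to C6 and C4. The axis may then racemise, CO2 may be taken up at the wrong carbon, or silanolate may be lost from C13 before trapping. The fallback sets out from stannane 18 and avoids any free carbanion. A Stille-type coupling of 18 with ethyl chloroformate (Pd2(dba)3, AsPh3, THF, rt) passes the allenyl group from tin to divalent palladium and on to the acyl carbon with retention, and should give the ethyl (Ra)-allenoate F1. Iodine in aqueous MeCN then closes the lactone through the ester carbonyl oxygen with loss of ethanol. The route is rejoined at 21.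

Risk 2, step 13. Closure to a strained E,E-cyclodecadiene competes with oligomerisation and with simple reduction of the C–I bond. The facial selectivity at the aldehyde also rests only on conformational control. The fallback sets out from 23 and accepts the opposite face. If closure delivers mainly the 8R alcohol F2, this epimer is esterified under Mitsunobu conditions (methacrylic acid, PPh3, DIAD, toluene, 0 °C). That reaction inverts C8 and installs the methacrylate at once, and the route is rejoined at 26.

Risk 3, step 9. Mesylate 17 is both allylic and propargylic. It may ionise with loss of configuration, or it may be attacked at C6 or C4 instead of C11. The fallback sets out from 16 and uses a leaving group that can be isolated, the methyl carbonate F3 (ClCO2Me, pyridine, CH2Cl2, 0 °C). Methoxycarbonylation with Pd(PPh3)4 under CO (1 atm) in MeOH/THF proceeds by anti SN2' oxidative addition of zerovalent palladium, CO insertion at C11 and capture by methoxide, and should give the methyl (Ra)-allenoate F4. Iodine in aqueous MeCN closes the lactone with loss of methanol. The route is rejoined at 21, bypassing 17 to 20.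

Further compounds
F1 | step 10 | ethyl (Ra)-allenoate, CO2Et on C11 | COc1ccc(COCC/C(C)=C/[C@H](O[Si](C)(C)C(C)(C)C)C/C(C)=C/C=[C@]=C(CO[Si](C)(C)C(C)(C)C)C(=O)OCC)cc1
F2 | step 13 | 8R epimer of 25 | O[C@@H]1C/C(C)=C/[C@H](O[Si](C)(C)C(C)(C)C)C/C(C)=C/[C@H]2OC(=O)C(CO[Si](C)(C)C(C)(C)C)=C12
F3 | step 9 | methyl carbonate of 16 | COc1ccc(COCC/C(C)=C/[C@H](O[Si](C)(C)C(C)(C)C)C/C(C)=C/[C@H](OC(=O)OC)C#CCO[Si](C)(C)C(C)(C)C)cc1
F4 | step 9 | methyl (Ra)-allenoate, CO2Me on C11 | COc1ccc(COCC/C(C)=C/[C@H](O[Si](C)(C)C(C)(C)C)C/C(C)=C/C=[C@]=C(CO[Si](C)(C)C(C)(C)C)C(=O)OC)cc1
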